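**Plan**
- Retrosynthetic cuts, in order: the four O–Si bonds; C2–C3 of ring C; the C=N2 bond at C3 (back to an acetyl group); the O1–CH2 bond of a benzyl ether that carries ring B; the C8–CH2 bond to the side chain; the C5 chain back to propargyl alcohol.
- Enabling feature: C2–H is benzylic, α to O1, and six atoms from C3 along C3–C4–C4a–C8a–O1–C2. A carbene at C3 of an aryl diazomethyl ketone can therefore insert into it and close ring C from a plain benzyl aryl ether.
- Forward order: the Z side chain is built from propargyl alcohol and attached to C8 of a purchased ring-A acetophenone; the two phenols are differentiated (5-O-silyl, then O1-benzyl bearing ring B); the acetyl group becomes the diazoketone; ring C closes last; one buffered fluoride step releases the target.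
- Stereochemistry: the Z olefin comes from a chelate-controlled anti-carbomagnesiation/iodination and is carried through stereoretentive steps. C2 (S) is set by a chiral dirhodium catalyst that selects one of the two enantiotopic benzylic hydrogens.

Key step: step 12

Assumption: Rh2(PTTL)4 is used as the enantiomer that favours the 2S product.

**Route**

Step 1
Reactants: 1 propargyl alcohol
Product: 3 (Z)-3-iodo-2-methylprop-2-en-1-ol, via cyclic alkenylmagnesium alkoxide 2 (not isolated)
Conditions: MeMgBr (2.5 equiv), CuI (10 mol %), THF/Et2O, −10 °C → rt; then I2, −10 °C → rt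
Reagents that add atoms: methylmagnesium bromide, C[Mg]Br; iodine, II
Why: Copper-catalysed anti-carbomagnesiation of the propargylic magnesium alkoxide places methyl on the internal carbon and magnesium on the terminal carbon cis to CH2O in a five-membered chelate, so iodinolysis with retention should give only the Z iodide and thereby fix the side-chain olefin geometry.

Step 2
Reactants: 3 (Z)-3-iodo-2-methylprop-2-en-1-ol
Product: 4 (Z)-tert-butyl[(3-iodo-2-methylprop-2-enyl)oxy]dimethylsilane
Conditions: TBSCl, imidazole, CH2Cl2, 0 °C → rt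
Reagents that add atoms: tert-butyldimethylsilyl chloride, CC(C)(C)[Si](C)(C)Cl
Why: Imidazole-promoted silylation of a primary allylic alcohol is routine, and the silyl ether is removed in the final fluoride step.

Step 3
Reactants: 4 (Z)-tert-butyl[(3-iodo-2-methylprop-2-enyl)oxy]dimethylsilane
Product: 5 (Z)-4-(tert-butyldimethylsilyloxy)-3-methylbut-2-en-1-ol
Conditions: Bu3SnCH2OH, Pd(PPh3)4 (5 mol %), 1,4-dioxane, 90 °C
Reagents that add atoms: (tributylstannyl)methanol, CCCC[Sn](CCCC)(CCCC)CO
Why: Migita–Kosugi–Stille hydroxymethylation of an alkenyl iodide retains olefin geometry under neutral conditions, which avoids an alkenyllithium (1,4 O→C silyl shift) and an alkoxide (silyl exchange between the two cis oxygens).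

Step 4
Reactants: 5 (Z)-4-(tert-butyldimethylsilyloxy)-3-methylbut-2-en-1-ol
Product: 6 (Z)-[(4-bromo-2-methylbut-2-enyl)oxy](tert-butyl)dimethylsilane
Conditions: CBr4, PPh3, 2,6-lutidine, CH2Cl2, 0 °C; used at once
Reagents that add atoms: carbon tetrabromide, BrC(Br)(Br)Br
Why: Appel bromination substitutes the primary allylic alcohol by SN2 at the unhindered carbon without allylic transposition or Z/E change, as in the nerol to neryl bromide conversion.

Step 5
Reactants: 6 (Z)-[(4-bromo-2-methylbut-2-enyl)oxy](tert-butyl)dimethylsilane; 7 1-(2,6-dihydroxy-4-methoxyphenyl)ethanone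
Product: 8 1-{3-[(2Z)-4-(tert-butyldimethylsilyloxy)-3-methylbut-2-enyl]-2,6-dihydroxy-4-methoxyphenyl}ethanone
Conditions: 7 (2 equiv), DBU (2 equiv), THF, 0 °C → rt, slow addition of 6
Reagents that add atoms: none
Why: Nuclear C-alkylation of a phloroacetophenone phenoxide should occur at the ring carbon between OH and OMe; the two such carbons are equivalent by symmetry so only one mono-C-alkyl isomer can form, SN2 at the primary allylic bromide keeps the Z olefin, and excess 7 limits double alkylation.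

Step 6
Reactants: 8 (C-alkylated dihydroxyacetophenone)
Product: 9 1-{3-[(2Z)-4-(tert-butyldimethylsilyloxy)-3-methylbut-2-enyl]-2-hydroxy-4-methoxy-6-(triisopropylsilyloxy)phenyl}ethanone
Conditions: TIPSOTf (1.05 equiv), 2,6-lutidine, CH2Cl2, −78 → 0 °C
Reagents that add atoms: triisopropylsilyl trifluoromethanesulfonate, CC(C)[Si](OS(=O)(=O)C(F)(F)F)(C(C)C)C(C)C
Why: Silylation with a bulky silyl triflate should be steered by sterics to the phenol flanked by H rather than by the side chain, and the remaining chelated, doubly flanked phenol should resist a second silylation.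

Step 7
Reactants: 10 3,4-dihydroxybenzaldehyde
Product: 11 3,4-bis(tert-butyldimethylsilyloxy)benzaldehyde
Conditions: TBSCl (2.3 equiv), imidazole, DMF, rt
Reagents that add atoms: tert-butyldimethylsilyl chloride, CC(C)(C)[Si](C)(C)Cl
Why: Imidazole-promoted bis-silylation of a catechol is standard, and silyl ethers are chosen so that all protecting groups fall together at the end.

Step 8
Reactants: 11 3,4-bis(tert-butyldimethylsilyloxy)benzaldehyde
Product: 12 [3,4-bis(tert-butyldimethylsilyloxy)phenyl]methanol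
Conditions: NaBH4, MeOH/THF, 0 °C
Reagents that add atoms: none
Why: Borohydride reduction of an aromatic aldehyde is fast at 0 °C and aryl silyl ethers tolerate it.

Step 9
Reactants: 9 (2-hydroxy-6-silyloxyacetophenone); 12 [3,4-bis(tert-butyldimethylsilyloxy)phenyl]methanol
Product: 13 1-{2-[3,4-bis(tert-butyldimethylsilyloxy)benzyloxy]-3-[(2Z)-4-(tert-butyldimethylsilyloxy)-3-methylbut-2-enyl]-4-methoxy-6-(triisopropylsilyloxy)phenyl}ethanone
Conditions: PPh3, DIAD, THF, 0 °C → rt
Reagents that add atoms: none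
Why: Mitsunobu etherification joins the chelated phenol to the primary benzylic alcohol under neutral conditions (as in O-alkylation of chelated 2-hydroxyaryl ketones), whereas carbonate bases would endanger the aryl silyl ethers.

Step 10
Reactants: 13 (benzyl ether acetophenone)
Product: 14 1-{aryl of 13}-4,4,4-trifluorobutane-1,3-dione
Conditions: LiHMDS (1.1 equiv), THF, −78 °C; CF3CO2CH2CF3, −78 °C; cold dilute HCl wash, crude taken on
Reagents that add atoms: 2,2,2-trifluoroethyl trifluoroacetate, O=C(OCC(F)(F)F)C(F)(F)F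
Why: Claisen-type trifluoroacetylation of the lithium enolate (first half of a detrifluoroacetylative diazo transfer) uses the only acidic site, the methyl ketone, and −78 °C should keep the ortho silyl ether from migrating to the enolate oxygen.

Step 11
Reactants: 14 (trifluoroacetyl ketone)
Product: 15 2-diazo-1-{2-[3,4-bis(tert-butyldimethylsilyloxy)benzyloxy]-3-[(2Z)-4-(tert-butyldimethylsilyloxy)-3-methylbut-2-enyl]-4-methoxy-6-(triisopropylsilyloxy)phenyl}ethanone
Conditions: MsN3, Et3N, H2O (1 equiv), MeCN, rt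
Reagents that add atoms: methanesulfonyl azide, CS(=O)(=O)N=[N+]=[N-]
Why: Regitz diazo transfer to the activated 1,3-diketone followed by loss of the trifluoroacetyl group as the acyl sulfonamide should give the terminal diazoketone, which avoids saponifying a hindered benzoate and making an acid chloride in the presence of silyl ethers.

Step 12
Reactants: 15 (aryl diazomethyl ketone)
Product: 16 (2S)-2-[3,4-bis(tert-butyldimethylsilyloxy)phenyl]-8-[(2Z)-4-(tert-butyldimethylsilyloxy)-3-methylbut-2-enyl]-7-methoxy-5-(triisopropylsilyloxy)chroman-4-one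
Conditions: Rh2(PTTL)4 (2 mol %, one antipode), CH2Cl2, 0 °C, slow addition of 15
Reagents that add atoms: none
Why: Rh(II) releases N2 from 15 to give an electrophilic acyl carbenoid at C3, which inserts in a concerted, asynchronous three-centre step with hydride-shift character into one benzylic C–H bond next to O1 and forms C2–C3. The closest known reaction is the dirhodium-carboxylate-catalysed intramolecular C–H insertion of 2-alkoxyaryl α-diazoketones to chroman-4-ones, including versions with chiral carboxylate ligands. Ring C closes as a six-membered ring by 1,6-insertion along C3–C4–C4a–C8a–O1–C2, because the 1,5-position is the ether oxygen itself. C2 is set by the catalyst alone: the chiral phthalimido-tert-leucinate pocket around the carbenoid should let only one of the two enantiotopic benzylic hydrogens reach the carbene, and the ligand antipode is chosen to give 2S. The step needs insertion to outrun attack of O1 on the carbenoid (oxonium ylide, then 1,2-benzyl shift to a 2-benzylbenzofuran-3-one); this is helped by the para-silyloxy group, which makes the benzylic C–H more hydridic, by the weakly basic aryl ether oxygen flanked on both sides, and by a bulky carboxylate catalyst at low temperature in a non-coordinating solvent. The other flank offers only a silyl ether with no α-C–H and a poorly nucleophilic oxygen, and the alkene on C8 is meta to the acyl carbon and cannot reach C3.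

Step 13
Reactants: 16 (tetrasilylated flavanone)
Product: 17 (2S)-2-(3,4-dihydroxyphenyl)-5-hydroxy-8-[(2Z)-4-hydroxy-3-methylbut-2-enyl]-7-methoxychroman-4-one (CNP0246822.1)
Conditions: TBAF/AcOH (1:1, excess), THF, 0 °C → rt
Reagents that add atoms: none
Why: Fluoride-mediated desilylation should cleave the three aryl and one primary alkyl silyl ethers in one operation, and the acetic acid buffer keeps the phenols protonated so that ring C cannot open by retro-oxa-Michael reaction and racemise C2.

**Compound list**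
1 | propargyl alcohol | C#CCO | starting material
2 | 4-methyl-2,5-dihydro-1,2-oxamagnesole (cyclic alkenylmagnesium alkoxide) | CC1=C[Mg]OC1 | intermediate
3 | (Z)-3-iodo-2-methylprop-2-en-1-ol | I/C=C(/C)CO | intermediate
4 | (Z)-tert-butyl[(3-iodo-2-methylprop-2-enyl)oxy]dimethylsilane | I/C=C(/C)CO[Si](C)(C)C(C)(C)C | intermediate
5 | (Z)-4-(tert-butyldimethylsilyloxy)-3-methylbut-2-en-1-ol | OC/C=C(/C)CO[Si](C)(C)C(C)(C)C | intermediate
6 | (Z)-[(4-bromo-2-methylbut-2-enyl)oxy](tert-butyl)dimethylsilane | BrC/C=C(/C)CO[Si](C)(C)C(C)(C)C | intermediate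
7 | 1-(2,6-dihydroxy-4-methoxyphenyl)ethanone | COc1cc(O)c(C(C)=O)c(O)c1 | starting material
8 | 1-{3-[(2Z)-4-(tert-butyldimethylsilyloxy)-3-methylbut-2-enyl]-2,6-dihydroxy-4-methoxyphenyl}ethanone | COc1cc(O)c(C(C)=O)c(O)c1C/C=C(/C)CO[Si](C)(C)C(C)(C)C | intermediate
9 | 1-{3-[(2Z)-4-(tert-butyldimethylsilyloxy)-3-methylbut-2-enyl]-2-hydroxy-4-methoxy-6-(triisopropylsilyloxy)phenyl}ethanone | COc1cc(O[Si](C(C)C)(C(C)C)C(C)C)c(C(C)=O)c(O)c1C/C=C(/C)CO[Si](C)(C)C(C)(C)C | intermediate
10 | 3,4-dihydroxybenzaldehyde | O=Cc1ccc(O)c(O)c1 | starting material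
11 | 3,4-bis(tert-butyldimethylsilyloxy)benzaldehyde | O=Cc1ccc(O[Si](C)(C)C(C)(C)C)c(O[Si](C)(C)C(C)(C)C)c1 | intermediate
12 | [3,4-bis(tert-butyldimethylsilyloxy)phenyl]methanol | OCc1ccc(O[Si](C)(C)C(C)(C)C)c(O[Si](C)(C)C(C)(C)C)c1 | intermediate
13 | 1-{2-[3,4-bis(tert-butyldimethylsilyloxy)benzyloxy]-3-[(2Z)-4-(tert-butyldimethylsilyloxy)-3-methylbut-2-enyl]-4-methoxy-6-(triisopropylsilyloxy)phenyl}ethanone | COc1cc(O[Si](C(C)C)(C(C)C)C(C)C)c(C(C)=O)c(OCc2ccc(O[Si](C)(C)C(C)(C)C)c(O[Si](C)(C)C(C)(C)C)c2)c1C/C=C(/C)CO[Si](C)(C)C(C)(C)C | intermediate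
14 | 1-{aryl of 13}-4,4,4-trifluorobutane-1,3-dione | COc1cc(O[Si](C(C)C)(C(C)C)C(C)C)c(C(=O)CC(=O)C(F)(F)F)c(OCc2ccc(O[Si](C)(C)C(C)(C)C)c(O[Si](C)(C)C(C)(C)C)c2)c1C/C=C(/C)CO[Si](C)(C)C(C)(C)C | intermediate
15 | 2-diazo-1-{aryl of 13}ethanone (aryl diazomethyl ketone) | COc1cc(O[Si](C(C)C)(C(C)C)C(C)C)c(C(=O)C=[N+]=[N-])c(OCc2ccc(O[Si](C)(C)C(C)(C)C)c(O[Si](C)(C)C(C)(C)C)c2)c1C/C=C(/C)CO[Si](C)(C)C(C)(C)C | intermediate
16 | (2S)-2-[3,4-bis(tert-butyldimethylsilyloxy)phenyl]-8-[(2Z)-4-(tert-butyldimethylsilyloxy)-3-methylbut-2-enyl]-7-methoxy-5-(triisopropylsilyloxy)chroman-4-one | COc1cc(O[Si](C(C)C)(C(C)C)C(C)C)c2c(c1C/C=C(/C)CO[Si](C)(C)C(C)(C)C)O[C@H](c1ccc(O[Si](C)(C)C(C)(C)C)c(O[Si](C)(C)C(C)(C)C)c1)CC2=O | intermediate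
17 | (2S)-2-(3,4-dihydroxyphenyl)-5-hydroxy-8-[(2Z)-4-hydroxy-3-methylbut-2-enyl]-7-methoxychroman-4-one | COc1cc(O)c2c(c1C/C=C(/C)CO)O[C@H](c1ccc(O)c(O)c1)CC2=O | target

**Step count**
Total: 13 steps. Longest linear sequence: 11 steps (1–6, then 9–13, from propargyl alcohol).

**Steps most likely to fail**

Step 12. The carbenoid may be captured by the lone pair of O1 (oxonium ylide, then 1,2-shift of the electron-rich benzyl group) faster than it inserts, and an acceptor-only carbenoid may discriminate the two enantiotopic hydrogens poorly. The fallback sets out from 9 and returns at 16. Condensation of 9 with DMF dimethyl acetal (toluene, 90 °C) should give the enaminone (E)-3-(dimethylamino)-1-{3-[(2Z)-4-(tert-butyldimethylsilyloxy)-3-methylbut-2-enyl]-2-hydroxy-4-methoxy-6-(triisopropylsilyloxy)phenyl}prop-2-en-1-one F1. Mild acid (PPTS, toluene, 60 °C) should close it to the chromone 8-[(2Z)-4-(tert-butyldimethylsilyloxy)-3-methylbut-2-enyl]-7-methoxy-5-(triisopropylsilyloxy)chromen-4-one F2. Commercial 4-bromocatechol is silylated (TBSCl, imidazole) to 4-bromo-1,2-bis(tert-butyldimethylsilyloxy)benzene F3. Bromine–lithium exchange (n-BuLi, THF, −78 °C), B(OiPr)3 and mild aqueous work-up then give [3,4-bis(tert-butyldimethylsilyloxy)phenyl]boronic acid F4. Rhodium-catalysed asymmetric 1,4-addition of F4 to F2 (Hayashi–Miyaura reaction; [Rh(OH)(cod)]2, an electron-poor atropisomeric bisphosphine such as MeO-F12-BIPHEP in the enantiomer that gives 2S, toluene/H2O, rt) would deliver 16, with C2 set by the ligand.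

Step 5. O-Alkylation of the phenoxide, a second alkylation, or alkylation of DBU may consume the bromide faster than the wanted C-alkylation. The fallback sets out from 7 and returns at 13. Mono-O-allylation of 7 (allyl bromide, K2CO3, acetone) gives 1-[2-(allyloxy)-6-hydroxy-4-methoxyphenyl]ethanone F5. Aromatic Claisen rearrangement (N,N-diethylaniline, 190 °C) moves the allyl group to the only free ortho carbon to give 1-(3-allyl-2,6-dihydroxy-4-methoxyphenyl)ethanone F6. Silylation as in step 6 gives 1-[3-allyl-2-hydroxy-4-methoxy-6-(triisopropylsilyloxy)phenyl]ethanone F7, and Mitsunobu coupling with 12 as in step 9 gives 1-{3-allyl-2-[3,4-bis(tert-butyldimethylsilyloxy)benzyloxy]-4-methoxy-6-(triisopropylsilyloxy)phenyl}ethanone F8. Lemieux–Johnson cleavage (OsO4 cat., NaIO4, 2,6-lutidine, dioxane/H2O) gives 2-{3-acetyl-2-[3,4-bis(tert-butyldimethylsilyloxy)benzyloxy]-6-methoxy-4-(triisopropylsilyloxy)phenyl}acetaldehyde F9. Still–Gennari olefination (methyl 2-[bis(2,2,2-trifluoroethoxy)phosphoryl]propanoate, KHMDS, 18-crown-6, THF, −78 °C) should give the Z enoate methyl (2Z)-4-{3-acetyl-2-[3,4-bis(tert-butyldimethylsilyloxy)benzyloxy]-6-methoxy-4-(triisopropylsilyloxy)phenyl}-2-methylbut-2-enoate F10. Excess DIBAL-H (CH2Cl2, −78 → 0 °C) reduces ester and ketone to the diol (2Z)-4-{2-[3,4-bis(tert-butyldimethylsilyloxy)benzyloxy]-3-(1-hydroxyethyl)-6-methoxy-4-(triisopropylsilyloxy)phenyl}-2-methylbut-2-en-1-ol F11 (racemic at the carbinol). Selective silylation of the primary alcohol (TBSCl, imidazole, 0 °C) gives 1-{2-[3,4-bis(tert-butyldimethylsilyloxy)benzyloxy]-3-[(2Z)-4-(tert-butyldimethylsilyloxy)-3-methylbut-2-enyl]-4-methoxy-6-(triisopropylsilyloxy)phenyl}ethanol F12, and Dess–Martin oxidation returns the ketone 13. Any ketone that survives the DIBAL step converges on 13 after the silylation.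

Step 9. The chelated phenol, flanked on both sides, may be too hindered to attack the oxyphosphonium ion, which would then be diverted to ring C-benzylation or decomposition. The fallback sets out from 12 (with 9) and returns at 13. Appel bromination of 12 (CBr4, PPh3, CH2Cl2, 0 °C) gives 4-(bromomethyl)-1,2-bis(tert-butyldimethylsilyloxy)benzene F13. Silver(I) oxide-promoted O-alkylation of 9 with F13 (Ag2O, 4 Å sieves, toluene, rt, dark) activates the halide rather than the phenol and should give 13 without a soluble base that could strip the aryl silyl ethers.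

**Further compounds**
F1 | step 12 | (E)-3-(dimethylamino)-1-{3-[(2Z)-4-(tert-butyldimethylsilyloxy)-3-methylbut-2-enyl]-2-hydroxy-4-methoxy-6-(triisopropylsilyloxy)phenyl}prop-2-en-1-one | COc1cc(O[Si](C(C)C)(C(C)C)C(C)C)c(C(=O)/C=C/N(C)C)c(O)c1C/C=C(/C)CO[Si](C)(C)C(C)(C)C
F2 | step 12 | 8-[(2Z)-4-(tert-butyldimethylsilyloxy)-3-methylbut-2-enyl]-7-methoxy-5-(triisopropylsilyloxy)chromen-4-one | COc1cc(O[Si](C(C)C)(C(C)C)C(C)C)c2c(c1C/C=C(/C)CO[Si](C)(C)C(C)(C)C)OC=CC2=O
F3 | step 12 | 4-bromo-1,2-bis(tert-butyldimethylsilyloxy)benzene | Brc1ccc(O[Si](C)(C)C(C)(C)C)c(O[Si](C)(C)C(C)(C)C)c1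
F4 | step 12 | [3,4-bis(tert-butyldimethylsilyloxy)phenyl]boronic acid | OB(O)c1ccc(O[Si](C)(C)C(C)(C)C)c(O[Si](C)(C)C(C)(C)C)c1
F5 | step 5 | 1-[2-(allyloxy)-6-hydroxy-4-methoxyphenyl]ethanone | COc1cc(O)c(C(C)=O)c(OCC=C)c1
F6 | step 5 | 1-(3-allyl-2,6-dihydroxy-4-methoxyphenyl)ethanone | COc1cc(O)c(C(C)=O)c(O)c1CC=C
F7 | step 5 | 1-[3-allyl-2-hydroxy-4-methoxy-6-(triisopropylsilyloxy)phenyl]ethanone | COc1cc(O[Si](C(C)C)(C(C)C)C(C)C)c(C(C)=O)c(O)c1CC=C
F8 | step 5 | 1-{3-allyl-2-[3,4-bis(tert-butyldimethylsilyloxy)benzyloxy]-4-methoxy-6-(triisopropylsilyloxy)phenyl}ethanone | COc1cc(O[Si](C(C)C)(C(C)C)C(C)C)c(C(C)=O)c(OCc2ccc(O[Si](C)(C)C(C)(C)C)c(O[Si](C)(C)C(C)(C)C)c2)c1CC=C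
F9 | step 5 | 2-{3-acetyl-2-[3,4-bis(tert-butyldimethylsilyloxy)benzyloxy]-6-methoxy-4-(triisopropylsilyloxy)phenyl}acetaldehyde | COc1cc(O[Si](C(C)C)(C(C)C)C(C)C)c(C(C)=O)c(OCc2ccc(O[Si](C)(C)C(C)(C)C)c(O[Si](C)(C)C(C)(C)C)c2)c1CC=O
F10 | step 5 | methyl (2Z)-4-{3-acetyl-2-[3,4-bis(tert-butyldimethylsilyloxy)benzyloxy]-6-methoxy-4-(triisopropylsilyloxy)phenyl}-2-methylbut-2-enoate | COc1cc(O[Si](C(C)C)(C(C)C)C(C)C)c(C(C)=O)c(OCc2ccc(O[Si](C)(C)C(C)(C)C)c(O[Si](C)(C)C(C)(C)C)c2)c1C/C=C(/C)C(=O)OC
F11 | step 5 | (2Z)-4-{2-[3,4-bis(tert-butyldimethylsilyloxy)benzyloxy]-3-(1-hydroxyethyl)-6-methoxy-4-(triisopropylsilyloxy)phenyl}-2-methylbut-2-en-1-ol (racemic carbinol) | COc1cc(O[Si](C(C)C)(C(C)C)C(C)C)c(C(C)O)c(OCc2ccc(O[Si](C)(C)C(C)(C)C)c(O[Si](C)(C)C(C)(C)C)c2)c1C/C=C(/C)CO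
F12 | step 5 | 1-{2-[3,4-bis(tert-butyldimethylsilyloxy)benzyloxy]-3-[(2Z)-4-(tert-butyldimethylsilyloxy)-3-methylbut-2-enyl]-4-methoxy-6-(triisopropylsilyloxy)phenyl}ethanol (racemic carbinol) | COc1cc(O[Si](C(C)C)(C(C)C)C(C)C)c(C(C)O)c(OCc2ccc(O[Si](C)(C)C(C)(C)C)c(O[Si](C)(C)C(C)(C)C)c2)c1C/C=C(/C)CO[Si](C)(C)C(C)(C)C
F13 | step 9 | 4-(bromomethyl)-1,2-bis(tert-butyldimethylsilyloxy)benzene | BrCc1ccc(O[Si](C)(C)C(C)(C)C)c(O[Si](C)(C)C(C)(C)C)c1
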